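Ring C is cut at O1–C2 and C4–C4a, which divides the target into a ring A phenol and a ring B cinnamoyl unit (C2–C3–C4). The key step joins them in one telescoped operation: the C,O-dilithio species of an ortho-iodophenol is acylated at the future C4a by a cinnamic Weinreb amide, and the released 2'-hydroxychalcone is closed at O1–C2 by a chiral amine-thiourea, which sets C2 as S. The step exploits the mirror symmetry of ring A: O1 lies para to the geranyl-bearing C6, so both carbons ortho to O1 are equivalent and only the 6-geranyl pattern can form, while O1, the only free hydroxyl, alone cyclises.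

Key step: step 7

Abbreviations: MOM = methoxymethyl, TIPS = triisopropylsilyl, geranyl = (2E)-3,7-dimethylocta-2,6-dien-1-yl.

Assumption: aldehyde 9 and phosphonate 11 are taken as commercial, and the 9-amino-9-deoxy-epi-quinidine thiourea is taken as the pseudoenantiomer that gives the 2S series (its quinine-derived counterpart would be used if the sense proved opposite).

Step 1
Reactants: 1 phloroglucinol (benzene-1,3,5-triol)
Product: 2 3,5-bis(methoxymethoxy)phenol
Conditions: MOMCl (2.1 equiv), i-Pr2NEt, DMF, 0 °C → rt
Reagents that add atoms: chloromethyl methyl ether (MOMCl), COCCl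
Why: Williamson-type O-alkylation of the phenoxides with the chloromethyl ether; the three hydroxyls are equivalent, so two equivalents of reagent should give the bis-ether as the main component of a statistical mixture from which the mono- and tris-ethers are separated and recycled.

Step 2
Reactants: 2 3,5-bis(methoxymethoxy)phenol
Product: 3 [3,5-bis(methoxymethoxy)phenoxy]triisopropylsilane
Conditions: TIPSCl, imidazole, DMF, rt
Reagents that add atoms: chlorotriisopropylsilane (TIPSCl), CC(C)[Si](Cl)(C(C)C)C(C)C
Why: Imidazole-promoted O-silylation of the one remaining phenol, which marks the future O1 and shields its two ortho carbons from metalation in the next step.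

Step 3
Reactants: 3 [3,5-bis(methoxymethoxy)phenoxy]triisopropylsilane; 4 geranyl bromide [(2E)-1-bromo-3,7-dimethylocta-2,6-diene]
Product: 6 [4-geranyl-3,5-bis(methoxymethoxy)phenoxy]triisopropylsilane, via aryllithium 5 (not isolated)
Conditions: n-BuLi (1.1 equiv), THF, 0 °C; then 4, −78 °C → rt
Reagents that add atoms: none
Why: Directed ortho-metalation at the only C–H flanked by two MOM ethers (the future C6), followed by SN2 alkylation of the aryllithium with the primary allylic bromide, which keeps the E geometry of the 2,3-alkene of the geranyl chain.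

Step 4
Reactants: 6 [4-geranyl-3,5-bis(methoxymethoxy)phenoxy]triisopropylsilane
Product: 8 4-geranyl-2-iodo-3,5-bis(methoxymethoxy)phenol, via tetrabutylammonium phenoxide 7 (not isolated)
Conditions: TBAF (1.05 equiv), THF, 0 °C; then NIS (1.0 equiv), −78 °C; H2O
Reagents that add atoms: N-iodosuccinimide (NIS), O=C1CCC(=O)N1I
Why: Fluoride-mediated cleavage of the aryl silyl ether, then electrophilic aromatic iodination of the phenoxide, which is far more nucleophilic than the trisubstituted alkenes; the para position is blocked by geranyl and the two ortho carbons are equivalent, so one equivalent of NIS at low temperature should give a single mono-iodide.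

Step 5
Reactants: 9 3-hydroxy-4,5-dimethoxybenzaldehyde
Product: 10 3,4-dimethoxy-5-(methoxymethoxy)benzaldehyde
Conditions: MOMCl, i-Pr2NEt, CH2Cl2, 0 °C → rt
Reagents that add atoms: chloromethyl methyl ether (MOMCl), COCCl
Why: Williamson-type O-alkylation protects the only phenol of ring B as a MOM ether that survives the organolithium step and leaves with the other two MOM groups at the end.

Step 6
Reactants: 10 3,4-dimethoxy-5-(methoxymethoxy)benzaldehyde; 11 diethyl {2-[methoxy(methyl)amino]-2-oxoethyl}phosphonate
Product: 12 (2E)-3-[3,4-dimethoxy-5-(methoxymethoxy)phenyl]-N-methoxy-N-methylprop-2-enamide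
Conditions: NaH, THF, 0 °C → rt
Reagents that add atoms: none
Why: Horner–Wadsworth–Emmons olefination with a stabilised phosphonate anion, which should give the E-enamide and installs C3 and C4 at the Weinreb amide oxidation level.

Step 7
Reactants: 8 4-geranyl-2-iodo-3,5-bis(methoxymethoxy)phenol; 12 (2E)-3-[3,4-dimethoxy-5-(methoxymethoxy)phenyl]-N-methoxy-N-methylprop-2-enamide
Product: 15 (2S)-2-[3,4-dimethoxy-5-(methoxymethoxy)phenyl]-6-geranyl-5,7-bis(methoxymethoxy)-2,3-dihydro-4H-chromen-4-one, via dilithio species 13 (not isolated), via 2'-hydroxychalcone 14 (not isolated)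
Conditions: n-BuLi (2.1 equiv), THF, −78 °C; 12, −78 → −20 °C; AcOH (2.2 equiv); filtration through a silica pad, solvent switch to toluene; 9-amino-9-deoxy-epi-quinidine 3,5-bis(trifluoromethyl)phenyl thiourea (20 mol %), toluene, rt
Reagents that add atoms: none
Why: Iodine–lithium exchange on the lithium phenoxide of 8 gives the C,O-dilithio species 13, whose aryl carbon (the future C4a) adds 1,2 to the N-methoxy-N-methylamide 12, and the acidic quench releases the 2'-hydroxychalcone 14 with the C4–C4a bond in place. The chiral amine-thiourea then closes the O1–C2 bond by an intramolecular oxa-Michael addition, a 6-endo-trig closure of ring C. The closest known reaction types are the acylation of aryllithiums by unsaturated Weinreb amides and the amine-thiourea-catalysed, biomimetic cyclisation of 2'-hydroxychalcones to flavanones. C2 is set by the catalyst: its quinuclidine nitrogen activates the O1–H as a general base while the thiourea binds the C4 carbonyl, so that O1 is delivered to the Si face of C2 of the E-enone, which gives 2S. The step needs 1,2- over 1,4-addition, closure through O1 and not through the oxygen on C5, and the 6-geranyl and not the 8-geranyl pattern; the hard aryllithium and the Weinreb amide secure the first, the MOM group on the C5 oxygen the second, and the mirror symmetry of ring A in 8 (both carbons ortho to O1 equivalent, geranyl para) the third. The cyclisation is run under kinetic control and stopped at full conversion, because the oxa-Michael addition is reversible and long exposure would erode the enantiomeric purity.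

Step 8
Reactants: 15 (2S)-2-[3,4-dimethoxy-5-(methoxymethoxy)phenyl]-6-geranyl-5,7-bis(methoxymethoxy)-2,3-dihydro-4H-chromen-4-one
Product: 16 (2S)-6-geranyl-5,7-dihydroxy-2-(3-hydroxy-4,5-dimethoxyphenyl)-2,3-dihydro-4H-chromen-4-one (CNP0228243.1)
Conditions: 3 M aq HCl, MeOH, 40 °C
Reagents that add atoms: none
Why: Acid-catalysed acetal methanolysis removes the three aryl MOM ethers; without base the retro-oxa-Michael ring opening that would scramble C2 is not available, and dilute acid at mild temperature should spare the geranyl alkenes.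

Compound list
1 | phloroglucinol (benzene-1,3,5-triol) | Oc1cc(O)cc(O)c1 | starting material
2 | 3,5-bis(methoxymethoxy)phenol | COCOc1cc(O)cc(OCOC)c1 | intermediate
3 | [3,5-bis(methoxymethoxy)phenoxy]triisopropylsilane | COCOc1cc(OCOC)cc(O[Si](C(C)C)(C(C)C)C(C)C)c1 | intermediate
4 | geranyl bromide, (2E)-1-bromo-3,7-dimethylocta-2,6-diene | BrC/C=C(\C)CCC=C(C)C | starting material
5 | [2,6-bis(methoxymethoxy)-4-(triisopropylsilyloxy)phenyl]lithium | [Li]c1c(OCOC)cc(O[Si](C(C)C)(C(C)C)C(C)C)cc1OCOC | intermediate
6 | [4-geranyl-3,5-bis(methoxymethoxy)phenoxy]triisopropylsilane | COCOc1cc(O[Si](C(C)C)(C(C)C)C(C)C)cc(OCOC)c1C/C=C(\C)CCC=C(C)C | intermediate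
7 | tetrabutylammonium 4-geranyl-3,5-bis(methoxymethoxy)phenoxide | CCCC[N+](CCCC)(CCCC)CCCC.[O-]c1cc(OCOC)c(C/C=C(\C)CCC=C(C)C)c(OCOC)c1 | intermediate
8 | 4-geranyl-2-iodo-3,5-bis(methoxymethoxy)phenol | COCOc1cc(O)c(I)c(OCOC)c1C/C=C(\C)CCC=C(C)C | intermediate
9 | 3-hydroxy-4,5-dimethoxybenzaldehyde | COc1cc(C=O)cc(O)c1OC | starting material
10 | 3,4-dimethoxy-5-(methoxymethoxy)benzaldehyde | COCOc1cc(C=O)cc(OC)c1OC | intermediate
11 | diethyl {2-[methoxy(methyl)amino]-2-oxoethyl}phosphonate | CCOP(=O)(CC(=O)N(C)OC)OCC | starting material
12 | (2E)-3-[3,4-dimethoxy-5-(methoxymethoxy)phenyl]-N-methoxy-N-methylprop-2-enamide | CON(C)C(=O)/C=C/c1cc(OC)c(OC)c(OCOC)c1 | intermediate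
13 | lithium 4-geranyl-2-lithio-3,5-bis(methoxymethoxy)phenoxide | [Li]Oc1cc(OCOC)c(C/C=C(\C)CCC=C(C)C)c(OCOC)c1[Li] | intermediate
14 | (2E)-1-[3-geranyl-6-hydroxy-2,4-bis(methoxymethoxy)phenyl]-3-[3,4-dimethoxy-5-(methoxymethoxy)phenyl]prop-2-en-1-one | COCOc1cc(O)c(C(=O)/C=C/c2cc(OC)c(OC)c(OCOC)c2)c(OCOC)c1C/C=C(\C)CCC=C(C)C | intermediate
15 | (2S)-2-[3,4-dimethoxy-5-(methoxymethoxy)phenyl]-6-geranyl-5,7-bis(methoxymethoxy)-2,3-dihydro-4H-chromen-4-one | COc1cc([C@@H]2CC(=O)c3c(cc(OCOC)c(C/C=C(\C)CCC=C(C)C)c3OCOC)O2)cc(OCOC)c1OC | intermediate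
16 | (2S)-6-geranyl-5,7-dihydroxy-2-(3-hydroxy-4,5-dimethoxyphenyl)-2,3-dihydro-4H-chromen-4-one (CNP0228243.1) | COc1cc([C@@H]2CC(=O)c3c(cc(O)c(C/C=C(\C)CCC=C(C)C)c3O)O2)cc(O)c1OC | target

Total step count: 8. Longest linear sequence: 6 steps (steps 1, 2, 3, 4, 7 and 8, from phloroglucinol 1).

Steps most likely to fail

Step 7. The enantioface discrimination in the oxa-Michael closure may be incomplete, through racemic background cyclisation by residual salts or through erosion by reversible ring opening, and conjugate addition of the aryllithium may compete with acylation. The fallback sets out from chalcone 14, this time purified by chromatography after the acylation stage. Sodium acetate in refluxing ethanol closes it to the racemic 2-[3,4-dimethoxy-5-(methoxymethoxy)phenyl]-6-geranyl-5,7-bis(methoxymethoxy)chroman-4-one F1. Asymmetric transfer hydrogenation with Cp*RhCl[(R,R)-TsDPEN] (1 mol %), HCO2H/Et3N, EtOAc, rt is then run as a kinetic resolution. The 2R enantiomer should be reduced to the cis-(2R,4R)-flavan-4-ol F2, and the unreacted ketone is the (2S)-flavanone 15, where the route is rejoined after chromatographic separation. The same resolution can serve to polish material of insufficient enantiomeric purity from the main step.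

Step 3. Unreacted aryllithium may be quenched by proton transfer from the doubly activated benzylic-allylic CH2 of the product, SN2' attack may give the branched linalyl isomer, and metalation may stray to a carbon next to the silyl ether. The fallback sets out from phloroglucinol 1 and geranyl bromide 4 and builds the C-geranyl bond by phenoxide C-alkylation instead of metalation. DBU in THF at rt should give 2-geranylbenzene-1,3,5-triol F3. TIPSCl (1.0 equiv) and imidazole in DMF at 0 °C should silylate the least hindered hydroxyl, the one para to the geranyl group, to give 2-geranyl-5-(triisopropylsilyloxy)benzene-1,3-diol F4. MOMCl and NaH in DMF then cap the two flanking hydroxyls and return to compound 6.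

Step 8. Acid-promoted cyclisation of the geranyl chain onto the freed hydroxyl at C5 or C7 (chroman formation), or hydration of its alkenes, may compete with acetal cleavage. The fallback sets out from 15 and avoids free Brønsted acid. TMSOTf and 2,2'-bipyridyl in CH2Cl2 at 0 °C exchange the three aryl MOM ethers for trimethylsilyl ethers to give the (2S)-5,7-bis(trimethylsilyloxy)-2-[3,4-dimethoxy-5-(trimethylsilyloxy)phenyl]-6-geranylchroman-4-one F5. Water in THF at rt then hydrolyses it to the target 16.

Further compounds
F1 | step 7 | racemic 2-[3,4-dimethoxy-5-(methoxymethoxy)phenyl]-6-geranyl-5,7-bis(methoxymethoxy)chroman-4-one | COc1cc(C2CC(=O)c3c(cc(OCOC)c(C/C=C(\C)CCC=C(C)C)c3OCOC)O2)cc(OCOC)c1OC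
F2 | step 7 | (2R,4R)-2-[3,4-dimethoxy-5-(methoxymethoxy)phenyl]-6-geranyl-5,7-bis(methoxymethoxy)chroman-4-ol | COc1cc([C@H]2C[C@@H](O)c3c(cc(OCOC)c(C/C=C(\C)CCC=C(C)C)c3OCOC)O2)cc(OCOC)c1OC
F3 | step 3 | 2-geranylbenzene-1,3,5-triol | Oc1cc(O)c(C/C=C(\C)CCC=C(C)C)c(O)c1
F4 | step 3 | 2-geranyl-5-(triisopropylsilyloxy)benzene-1,3-diol | CC(C)[Si](Oc1cc(O)c(C/C=C(\C)CCC=C(C)C)c(O)c1)(C(C)C)C(C)C
F5 | step 8 | (2S)-2-[3,4-dimethoxy-5-(trimethylsilyloxy)phenyl]-6-geranyl-5,7-bis(trimethylsilyloxy)chroman-4-one | COc1cc([C@@H]2CC(=O)c3c(cc(O[Si](C)(C)C)c(C/C=C(\C)CCC=C(C)C)c3O[Si](C)(C)C)O2)cc(O[Si](C)(C)C)c1OC
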